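(The runs are simulated with made-up constants; scatter was added.)

Time was the thing to reckon with: at 25 h the alder flask stood at its last reading, and the choice was to wait, to add catalyst, or to pull target out.

| flask | starting material | catalyst | remark | time |
|---|---|---|---|---|
| alder | 3 M | 0.1 mol% | the very flask that is asked about, followed so far |  |
| oak | 1.5 M | 0.1 mol% | run made earlier |  |
| flask | 3.0 M | 0.1 mol% |  | 25 h |

| run | time / h | target / % |
|---|---|---|
| alder | 2.00 | 15.5 |
| alder | 3.00 | 22.0 |
| alder | 6.00 | 28.5 |
| alder | 10.0 | 29.5 |
| alder | 15.0 | 28.0 |
| alder | 25.0 | 22.7 |
| oak | 0.833 | 2.3 |
| oak | 1.50 | 4.5 |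
| oak | 2.50 | 9.1 |
| oak | 3.00 | 11.4 |
| oak | 4.00 | 14.7 |
| oak | 5.00 | 18.1 |

(readings scatter by 0.3 percentage points)

- violet: change nothing and wait 12 h more
- grey: at 25 h add catalyst, 100% of the amount charged, then wait 12 h
- amber: at 25 h take out 90% of the target then present, then wait 12 h

- target taken out counts as made
- additions bring no volume worth counting

- target, in percent of the starting material first charged, at 25 h
- which option adds most target ("none" when 2 percentage points or less is all one gets) (violet / grey / amber / none)
- target present, with what was taken out counted in, in percent of the starting material first charged, after violet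
- target present, with what was taken out counted in, in percent of the starting material first charged, after grey

I treated the wait as a correction to what already stood in alder. Its last reading gave [target] at 25 h, 22.7%. Its last two readings gave the loss constant λ, the fraction of the target lost per hour past the peak, taken as pseudo-first-order:

λ = ln(28.0% / 22.7%) / 10.0 h = 0.0210 h⁻¹

Waiting 12 h then left

violet: 22.7% · exp(−λ · 12 h) = 17.6%

Taking out 90% put that share beyond the loss. With λ acting on the remainder and no target regrown, the count was

amber floor: 22.2%

So the floor stood higher than violet. The weak link was λ, which rested on two readings of a fall that had not been steady. I reforged it by taking 2 λ: violet dropped to 13.7%, while the amber floor moved to 21.8%. I committed to amber over violet; my reckoning gave no number for grey.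

The forecast differed. It gave 22.7% now, 17.5% after violet and 28% after grey, and chose grey, on the suggestion that “the target poisons the catalyst”.

The flask gave 22.6% at 25 h, and the best option was amber: it changed the target by 9 percentage points, more than violet with −4.5 points or grey with −5.2 points, and grey ended at 17.4%. At 25 h the catalyst stood at 100% of its charge, and the forward half-life of target passing into isomer of the product A, 1.4 h, was shorter than that time. Put to use again, λ gave 17.6% for violet against the computed 18.1%. The amber floor meant a change of −0.50 points, so the rest of the gain was target made after the removal.

    starting material + catalyst ⇌ target + catalyst, rate k1*[starting material]*[catalyst] forward; the back reaction follows from the equilibrium constant (K = 2.62, k = 0.00767 L mol⁻¹ s⁻¹)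
    target + catalyst ⇌ isomer of the product A + catalyst, rate k2*[catalyst]*[target] forward; the back reaction follows from the equilibrium constant (K = 0.744, k = 0.0444 L mol⁻¹ s⁻¹)
    isomer of the product A + catalyst ⇌ isomer of the product B + catalyst, rate k3*[catalyst]*[isomer of the product A] forward; the back reaction follows from the equilibrium constant (K = 0.700, k = 0.0366 L mol⁻¹ s⁻¹)
    isomer of the product B + catalyst ⇌ starting material + catalyst, rate k4*[catalyst]*[isomer of the product B] forward; the back reaction follows from the equilibrium constant (k = 0.285 L mol⁻¹ s⁻¹)
    starting material → uncatalysed product (k = 3.95 × 10⁻⁵ s⁻¹)

A neighbour flask with the same charge, read at 4.0 d: λ carried from 22.7% gave 5.11%. The computed target there was 6.06%.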